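The data come from a simulation for an exercise, noise included.

Read the two earlier runs by the time each takes to reach about the same amount of target, which gives the quick number you asked for. The south-east run, at 75 °C, reads 35% after 6.00 min, and the east run, at 90 °C, reads 34% after 1.50 min. So about the same amount takes 4.00 times as long in the cooler run. We call this ratio s, the clock factor: the factor by which minutes at the lower of these two temperatures count for less than minutes at the higher. It is a reading with a scatter of 1.5 percentage points, and it carries the change of charge too, 0.021 M against 0.033 M.

| setting | south-east | east | birch | cedar | larch |
|---|---|---|---|---|---|
| substrate | 0.021 M | 0.033 M | 0.015 M | 0.015 M | 0.015 M |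
| temperature | 75 °C | 90 °C |  | 100 °C | 80 °C |
| remark | run made earlier | run made earlier | at 80 °C until 2.5 min, from then on at 100 °C |  |  |
| time |  |  | 5.0 min | 5.0 min | 5.0 min |

| run | time / min | target / % |
|---|---|---|
| south-east | 1.33 | 3 |
| south-east | 2.50 | 10 |
| south-east | 3.00 | 14 |
| south-east | 6.00 | 35 |
| south-east | 10.0 | 54 |
| south-east | 15.0 | 66 |
| east | 0.500 | 9 |
| east | 1.50 | 34 |
| east | 3.00 | 62 |
| east | 4.00 | 71 |
| east | 6.00 | 79 |
| east | 8.00 | 83 |

(readings scatter by 1.5 percentage points)

1. which flask leads in amount of target, in percent of the substrate charged ("all alike" within 1.5 percentage points) (birch / cedar / larch / all alike)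
2. how much target is there at the end, in percent of the substrate charged: birch
3. how much target is there at the end, in percent of the substrate charged: cedar
4. how much target is there at the end, in percent of the substrate charged: larch

- the earlier runs were read with a standard deviation of 1.5 percentage points
- a reading or a percentage of target counts all its forms, free or not

We let s compound evenly with the degrees, which turns each flask's minutes into minutes of an earlier run. Larch's 5.0 min at 80 °C becomes 7.94 min at 75 °C, where the south-east run gives about 44.2%. On the east clock birch's two halves add up to 7.29 min, which gives about 81.6%. Cedar's minutes become 12.6 min, past the last east reading of 83%, so we put cedar above that reading and in the lead.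

Your forecast also names cedar, with 80% there, 75% in birch and 43% in larch, and it says the sag in the runs “suggests an active species dying”, with other readings still open. We part on cedar, where its number stands below that last east reading and ours above, and on birch, 75% against our 81.6%.

Cedar leads with 92.5%, 12 points above the forecast, then birch with 86.1% and larch with 46.7%. The equations behind them are these:

    substrate → intermediate (k = 0.0540 /s, Ea = 103 kJ/mol)
    intermediate → target (k = 0.0290 /s, Ea = 103 kJ/mol)
    substrate + target ⇌ idle adduct, settled at all times (K = 950 /M, ΔH = 14.0 kJ/mol)
    (constants at 100 °C)

In cedar the step from substrate to intermediate had half of its turnover up to 5.0 min done by 0.204 min, earlier than the step from intermediate to target at 0.763 min. At 2.50 min cedar held 83.7% of target, bound form counted, and 4.06% of intermediate, and at 5.00 min it held 1.10% of intermediate. Cedar passed the east reading its clock time lay beyond by 9.5 points, and larch stood at 46.7% against our 44.2%. The same flask as cedar run at 75 °C has 1.25 min on the east clock, where the east run gives about 27.7%. That flask ended with 27.4% of target.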